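## Retrosynthetic overview

1. Target ⇒ acyclic alkynone–malonate. One base-initiated cascade closes ring A (cyclohexanone, C1–C9, γ-Dieckmann) and then ring B (C2–C3–C4 bridge): the expelled methoxide adds to the ynone (C2–OMe) and the allenolate closes C3–C4.
2. Alkynone–malonate ⇒ terminal alkyne + benzoyl chloride (acyl Sonogashira) ⇒ primary triflate + dimethyl lavandulylmalonate (quaternary C5).
3. Triflate ⇒ alkynol ⇒ trans-diprenyl δ-lactol (Ohira–Bestmann) ⇒ C2-symmetric diol (selective IBX mono-oxidation) ⇒ two-directional Evans prenylation of the 3,3-dimethylglutaryl bis-imide (sets C7).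
4. Lavandulylmalonate ⇒ (S)-lavandulyl iodide ⇒ (S)-lavandulol ⇒ Evans deconjugative prenylation of the N-senecioyl imide.

Assumption: PPAP numbering is used throughout (C1 prenyl bridgehead, C2 C–OMe, C3 C–benzoyl, C4 C=O, C5 lavandulyl bridgehead, C6 CH2, C7 CH–prenyl, C8 CMe2, C9 bridging C=O); prenyl = 3-methylbut-2-en-1-yl, lavandulyl = 5-methyl-2-(prop-1-en-2-yl)hex-4-en-1-yl; enantiopure lavandulol is not taken as purchasable; a lactol and its open-chain hydroxy-aldehyde tautomer are treated as one compound.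

## Route

Step 1
Reactants: 1 (S)-4-benzyl-1,3-oxazolidin-2-one; 2 3-methylbut-2-enoyl chloride
Product: 3 (S)-4-benzyl-3-(3-methylbut-2-enoyl)-1,3-oxazolidin-2-one
Conditions: n-BuLi, THF, −78 °C; then 2, −78 → 0 °C
Reagents that add atoms: 3-methylbut-2-enoyl chloride (2), CC(C)=CC(=O)Cl
Why: N-acylation of the lithiated oxazolidinone (Evans imide formation); no new stereocentre.

Step 2
Reactants: 3; 4 prenyl bromide (1-bromo-3-methylbut-2-ene)
Product: 5 (4S)-4-benzyl-3-[(2S)-5-methyl-2-(prop-1-en-2-yl)hex-4-enoyl]-1,3-oxazolidin-2-one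
Conditions: NaHMDS, THF, −78 °C; then 4, −78 → −40 °C
Reagents that add atoms: prenyl bromide (4), CC(C)=CCBr
Why: Evans deconjugative α-alkylation: γ-deprotonation gives the chelated Z-sodium dienolate, which is prenylated at the α-carbon on the face opposite the benzyl group, setting the lavandulyl stereocentre.

Step 3
Reactants: 5
Product: 6 (S)-lavandulol [(2S)-5-methyl-2-(prop-1-en-2-yl)hex-4-en-1-ol]
Conditions: LiBH4, H2O (1.1 equiv), Et2O, 0 °C
Reagents that add atoms: none
Why: Reductive cleavage of the exocyclic imide carbonyl under non-basic conditions, so the allylic α-centre neither epimerises nor conjugates; the auxiliary is recovered.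

Step 4
Reactants: 6
Product: 7 (S)-lavandulyl iodide [(3S)-3-(iodomethyl)-2,6-dimethylhepta-1,5-diene]
Conditions: I2, PPh3, imidazole, CH2Cl2, 0 °C → rt
Reagents that add atoms: iodine, II
Why: Appel-type (Garegg–Samuelsson) iodination by SN2 at the primary carbon; the stereocentre is not involved.

Step 5
Reactants: 7; 8 dimethyl malonate
Product: 9 dimethyl 2-[(2R)-5-methyl-2-(prop-1-en-2-yl)hex-4-en-1-yl]propanedioate (dimethyl lavandulylmalonate; same spatial arrangement as 6, descriptor changes by CIP)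
Conditions: 8 (3 equiv), NaH (2.5 equiv), THF/DMF, 0 → 50 °C
Reagents that add atoms: dimethyl malonate (8), COC(=O)CC(=O)OC
Why: Malonic ester SN2 alkylation with the soft sodium enolate in excess, which suppresses dialkylation and E2.

Step 6
Reactants: 10 3,3-dimethylglutaric anhydride; 1 (S)-4-benzyl-1,3-oxazolidin-2-one (2.1 equiv)
Product: 13 3,3'-(3,3-dimethylpentanedioyl)bis[(4S)-4-benzyl-1,3-oxazolidin-2-one], via mono-imide lithium carboxylate 11 (not isolated), via mixed pivalic anhydride 12 (not isolated)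
Conditions: 1 (1.0 equiv), n-BuLi, THF, −78 °C, then 10, → 0 °C; PivCl, 0 °C; then lithiated 1 (1.1 equiv), −78 → 0 °C
Reagents that add atoms: (S)-4-benzyl-1,3-oxazolidin-2-one (1), O=C1N[C@@H](Cc2ccccc2)CO1
Why: Anhydride opening by the lithiated oxazolidinone, then mixed-anhydride N-acylation at the less hindered carbonyl installs the second auxiliary; no new stereocentre.

Step 7
Reactants: 13; 4 prenyl bromide (6 equiv)
Product: 14 3,3'-[(2S,4S)-3,3-dimethyl-2,4-bis(3-methylbut-2-en-1-yl)pentanedioyl]bis[(4S)-4-benzyl-1,3-oxazolidin-2-one]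
Conditions: NaHMDS (2.4 equiv), THF, −78 °C; then 4, −78 → −35 °C
Reagents that add atoms: prenyl bromide (4), CC(C)=CCBr
Why: Two-directional Evans alkylation: each chelated Z-enolate is prenylated anti to its benzyl group, giving the C2-symmetric (2S,4S) product; one new centre becomes C7 of the target and its twin (future C1) is erased later.

Step 8
Reactants: 14
Product: 15 (2S,4S)-3,3-dimethyl-2,4-bis(3-methylbut-2-en-1-yl)pentane-1,5-diol
Conditions: LiBH4, H2O (2.2 equiv), Et2O/THF, 0 °C → rt
Reagents that add atoms: none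
Why: Reductive removal of both auxiliaries (imide to primary alcohol) without touching the stereocentres or the alkenes.

Step 9
Reactants: 15
Product: 16 (3S,5S)-4,4-dimethyl-3,5-bis(3-methylbut-2-en-1-yl)tetrahydro-2H-pyran-2-ol (trans lactol; anomer mixture)
Conditions: IBX (1.15 equiv), DMSO, rt
Reagents that add atoms: none
Why: Selective IBX oxidation of a diol to a lactol: the two hydroxymethyl groups are homotopic (C2 axis), the δ-hydroxy aldehyde closes at once to the six-membered hemiacetal (gem-dimethyl effect), and IBX oxidises hemiacetals only sluggishly, so the ends are differentiated without a protecting group; C3 and C5 are untouched and the anomeric centre is of no consequence.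

Step 10
Reactants: 16; 17 dimethyl (1-diazo-2-oxopropyl)phosphonate (Ohira–Bestmann reagent)
Product: 18 (2S,4R)-4-ethynyl-3,3,7-trimethyl-2-(3-methylbut-2-en-1-yl)oct-6-en-1-ol
Conditions: 17 (2 equiv), K2CO3 (3 equiv), MeOH, 0 °C → rt
Reagents that add atoms: dimethyl (1-diazo-2-oxopropyl)phosphonate (17), COP(=O)(OC)C(=[N+]=[N-])C(C)=O
Why: Ohira–Bestmann (Seyferth–Gilbert) homologation of the open hydroxy-aldehyde tautomer of the lactol turns the hemiacetal carbon into the C2≡C3 alkyne and frees the C6 hydroxyl; C7 is untouched, and the α-centre, flanked by the quaternary carbon, is not epimerised under these mild conditions and is in any case erased in step 14.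

Step 11
Reactants: 18
Product: 19 (2S,4R)-4-ethynyl-3,3,7-trimethyl-2-(3-methylbut-2-en-1-yl)oct-6-en-1-yl trifluoromethanesulfonate
Conditions: Tf2O, pyridine, CH2Cl2, −78 → −20 °C (used at once)
Reagents that add atoms: trifluoromethanesulfonic anhydride, O=S(=O)(OS(=O)(=O)C(F)(F)F)C(F)(F)F
Why: Sulfonylation of the primary alcohol gives a leaving group reactive enough for SN2 at this β-branched carbon.

Step 12
Reactants: 19; 9 dimethyl lavandulylmalonate (1.3 equiv)
Product: 20 dimethyl 2-[(2R,4R)-4-ethynyl-3,3,7-trimethyl-2-(3-methylbut-2-en-1-yl)oct-6-en-1-yl]-2-[(2R)-5-methyl-2-(prop-1-en-2-yl)hex-4-en-1-yl]propanedioate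
Conditions: 9, NaH (1.2 equiv), THF, 0 °C; then 19, 0 °C → rt
Reagents that add atoms: dimethyl lavandulylmalonate (9), C=C(C)[C@H](CC=C(C)C)CC(C(=O)OC)C(=O)OC
Why: SN2 C-alkylation of the tertiary malonate sodium enolate (tight ion pair in THF) by the primary triflate builds quaternary C5; the alkyne C–H is not acidic enough to interfere.

Step 13
Reactants: 20; 21 benzoyl chloride
Product: 22 dimethyl 2-[(2R,4S)-3,3,7-trimethyl-2-(3-methylbut-2-en-1-yl)-4-(3-oxo-3-phenylprop-1-yn-1-yl)oct-6-en-1-yl]-2-[(2R)-5-methyl-2-(prop-1-en-2-yl)hex-4-en-1-yl]propanedioate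
Conditions: PhCOCl, PdCl2(PPh3)2 (2 mol%), CuI (4 mol%), Et3N, THF, rt, Ar
Reagents that add atoms: benzoyl chloride (21), O=C(Cl)c1ccccc1
Why: Pd/Cu-catalysed acyl Sonogashira coupling gives the ynone under conditions too mild to affect the esters or alkenes.

Step 14
Reactants: 22
Product: 24 target CNP0385193.1, via monocyclic alkynyl ketone 23 (not isolated)
Conditions: LiTMP (1.3 equiv; from TMPH/n-BuLi, THF, 0 °C), 22 added at −78 °C (0.01 M), DMPU (4 equiv), −78 → 0 °C; H2O
Reagents that add atoms: none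
Why: Proposed new method: γ-deprotonation of the ynone (only acidic C–H) gives a cumulenolate whose γ-carbon C1 can only reach a malonate ester through a six-membered chair (C7-prenyl, C1-prenyl and C5-lavandulyl equatorial, alkynyl and remaining ester cis-diaxial, hence 7-exo and the (1R,5R) bridgeheads from C7), closing ring A as 23 in a reversible γ-Dieckmann that corrects wrong diastereomers; the expelled LiOMe adds to the restored ynone at C2 and the allenolate C-acylates the axial ester (C3–C4), irreversibly closing ring B with the methoxy group fixed at C2; closest known reaction types are γ-deprotonation of 2-alkynoates/ynones to allenyl enolates, γ-acylation of 1,3-diketone dianions, and nucleophile-triggered conjugate addition–aldol/Dieckmann cyclisations of ynones.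

## Compound list

1 | (S)-4-benzyl-1,3-oxazolidin-2-one | O=C1N[C@@H](Cc2ccccc2)CO1 | starting material
2 | 3-methylbut-2-enoyl chloride | CC(C)=CC(=O)Cl | starting material
3 | (S)-4-benzyl-3-(3-methylbut-2-enoyl)-1,3-oxazolidin-2-one | CC(C)=CC(=O)N1[C@@H](Cc2ccccc2)COC1=O | intermediate
4 | prenyl bromide | CC(C)=CCBr | starting material
5 | (4S)-4-benzyl-3-[(2S)-5-methyl-2-(prop-1-en-2-yl)hex-4-enoyl]-1,3-oxazolidin-2-one | C=C(C)[C@H](CC=C(C)C)C(=O)N1[C@@H](Cc2ccccc2)COC1=O | intermediate
6 | (S)-lavandulol | C=C(C)[C@H](CC=C(C)C)CO | intermediate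
7 | (S)-lavandulyl iodide | C=C(C)[C@H](CC=C(C)C)CI | intermediate
8 | dimethyl malonate | COC(=O)CC(=O)OC | starting material
9 | dimethyl 2-[(2R)-5-methyl-2-(prop-1-en-2-yl)hex-4-en-1-yl]propanedioate | C=C(C)[C@H](CC=C(C)C)CC(C(=O)OC)C(=O)OC | intermediate
10 | 3,3-dimethylglutaric anhydride | CC1(C)CC(=O)OC(=O)C1 | starting material
11 | lithium 5-[(4S)-4-benzyl-2-oxo-1,3-oxazolidin-3-yl]-3,3-dimethyl-5-oxopentanoate (not isolated) | [Li+].[O-]C(=O)CC(C)(C)CC(=O)N1[C@@H](Cc2ccccc2)COC1=O | intermediate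
12 | mixed pivalic anhydride of the acid of 11 (not isolated) | CC(C)(C)C(=O)OC(=O)CC(C)(C)CC(=O)N1[C@@H](Cc2ccccc2)COC1=O | intermediate
13 | 3,3'-(3,3-dimethylpentanedioyl)bis[(4S)-4-benzyl-1,3-oxazolidin-2-one] | O=C(CC(C)(C)CC(=O)N1[C@@H](Cc2ccccc2)COC1=O)N1[C@@H](Cc2ccccc2)COC1=O | intermediate
14 | (2S,4S)-2,4-diprenyl bis-imide | O=C(N1[C@@H](Cc2ccccc2)COC1=O)[C@@H](CC=C(C)C)C(C)(C)[C@H](CC=C(C)C)C(=O)N1[C@@H](Cc2ccccc2)COC1=O | intermediate
15 | (2S,4S)-3,3-dimethyl-2,4-bis(3-methylbut-2-en-1-yl)pentane-1,5-diol | OC[C@@H](CC=C(C)C)C(C)(C)[C@H](CC=C(C)C)CO | intermediate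
16 | (3S,5S)-4,4-dimethyl-3,5-bis(3-methylbut-2-en-1-yl)tetrahydro-2H-pyran-2-ol (trans lactol; anomer mixture; ring–chain tautomer of the δ-hydroxy aldehyde) | OC1OC[C@@H](CC=C(C)C)C(C)(C)[C@@H]1CC=C(C)C | intermediate
17 | dimethyl (1-diazo-2-oxopropyl)phosphonate | COP(=O)(OC)C(=[N+]=[N-])C(C)=O | starting material
18 | (2S,4R)-4-ethynyl-3,3,7-trimethyl-2-(3-methylbut-2-en-1-yl)oct-6-en-1-ol | OC[C@@H](CC=C(C)C)C(C)(C)[C@H](CC=C(C)C)C#C | intermediate
19 | triflate of 18 | O=S(=O)(OC[C@@H](CC=C(C)C)C(C)(C)[C@H](CC=C(C)C)C#C)C(F)(F)F | intermediate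
20 | quaternary malonate with terminal alkyne (C5 carries lavandulyl and the C6–C1 chain) | C=C(C)[C@H](CC=C(C)C)CC(C(=O)OC)(C(=O)OC)C[C@@H](CC=C(C)C)C(C)(C)[C@H](CC=C(C)C)C#C | intermediate
21 | benzoyl chloride | O=C(Cl)c1ccccc1 | starting material
22 | alkynone–malonate (benzoyl on the alkyne terminus of 20) | C=C(C)[C@H](CC=C(C)C)CC(C(=O)OC)(C(=O)OC)C[C@@H](CC=C(C)C)C(C)(C)[C@H](CC=C(C)C)C#CC(=O)c1ccccc1 | intermediate
23 | methyl 1-lavandulyl-4,4-dimethyl-2-oxo-3-(3-oxo-3-phenylprop-1-yn-1-yl)-3,5-diprenylcyclohexane-1-carboxylate; ester and alkynyl cis-diaxial, the three alkyl groups equatorial (not isolated) | C=C(C)[C@H](CC=C(C)C)C[C@@]1(C(=O)OC)C[C@@H](CC=C(C)C)C(C)(C)[C@](CC=C(C)C)(C#CC(=O)c2ccccc2)C1=O | intermediate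
24 | CNP0385193.1: (1R,5R,7R)-3-benzoyl-2-methoxy-8,8-dimethyl-1,7-diprenyl-5-[(2R)-lavandulyl]bicyclo[3.3.1]non-2-ene-4,9-dione (PPAP numbering; 7-prenyl exo) | C=C(C)[C@H](CC=C(C)C)C[C@@]12C[C@@H](CC=C(C)C)C(C)(C)[C@@](CC=C(C)C)(C1=O)C(OC)=C(C(=O)c1ccccc1)C2=O | target

## Step count

Total steps: 14. Longest linear sequence: 9 (steps 6–14, from 10; the lavandulyl branch, steps 1–5, joins at step 12).

## Steps most likely to fail, with fallbacks

Step 14 (cascade bicyclisation). The γ-Dieckmann is an uphill pre-equilibrium and the methoxide relay is untested. The fallback sets out from 22 and comes back at 24. Hydration of the ynone (pyrrolidine, then aqueous AcOH) gives the 1,3-diketone F1. LDA (2.3 equiv, THF, −78 → 0 °C) forms its dianion; the γ-carbanion (C1) closes ring A by Dieckmann and the diketonate carbon (C3) then closes ring B onto the second ester, a polyketide-type double Claisen driven by the stable triketone enolate, giving the enolised triketone F2. TMSCHN2 in MeOH/toluene O-methylates F2 to 24 together with the 4-methoxy regioisomer F3. The isomers are separated by chromatography, and F3 is demethylated (LiCl, DMSO) back to F2 and recycled.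

Step 12 (quaternary C5 by SN2). The tertiary malonate may O-alkylate or react slowly with the β-branched triflate. The fallback sets out from 19 and comes back at 20. Excess sodium dimethyl malonate (from 8) is alkylated by 19 to the monoalkyl malonate F4, where the nucleophile is unhindered. The quaternary centre is then made in the other sense with the less hindered electrophile, (S)-lavandulyl iodide 7 (NaH, DMF, 50 °C), which gives 20.

Step 7 (double prenylation flanking the quaternary carbon). The second alkylation may stall or the bis-enolate may decompose. The fallback sets out from 10 and comes back at 16. Methanolysis (MeOH, DMAP) gives monomethyl 3,3-dimethylglutarate F5. Acylation of 1 (PivCl, Et3N, LiCl) gives the imide ester F6. A single Evans prenylation (NaHMDS, 4) gives the (S)-configured imide ester F7, which sets C7. LiBH4 reduction followed by acid-promoted lactonisation gives the mono-prenyl lactone F8. Alkylation of the lactone lithium enolate (LDA, 4, THF, −78 °C) is expected to give the trans-diprenyl lactone F9, by chair-like axial attack away from the adjacent axial methyl and trans to the C5 side chain; that centre is erased in step 14 in any case. DIBAL-H (CH2Cl2, −78 °C) reduces F9 to the lactol 16.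

## Further compounds

F1 | step 14 | dimethyl malonate of 22 with the ynone hydrated to the 1-phenylbutane-1,3-dione unit (C1 configuration drawn as retained; it is lost in the next operation) | C=C(C)[C@H](CC=C(C)C)CC(C(=O)OC)(C(=O)OC)C[C@@H](CC=C(C)C)C(C)(C)[C@H](CC=C(C)C)C(=O)CC(=O)c1ccccc1
F2 | step 14 | O-demethyl target: 3-benzoyl-2-hydroxy-8,8-dimethyl-1,7-diprenyl-5-lavandulylbicyclo[3.3.1]non-2-ene-4,9-dione (one enol tautomer) | C=C(C)[C@H](CC=C(C)C)C[C@@]12C[C@@H](CC=C(C)C)C(C)(C)[C@@](CC=C(C)C)(C1=O)C(O)=C(C(=O)c1ccccc1)C2=O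
F3 | step 14 | 4-methoxy regioisomer of the target: 3-benzoyl-4-methoxy-8,8-dimethyl-1,7-diprenyl-5-lavandulylbicyclo[3.3.1]non-3-ene-2,9-dione | C=C(C)[C@H](CC=C(C)C)C[C@@]12C[C@@H](CC=C(C)C)C(C)(C)[C@@](CC=C(C)C)(C1=O)C(=O)C(C(=O)c1ccccc1)=C2OC
F4 | step 12 | dimethyl 2-[(2R,4R)-4-ethynyl-3,3,7-trimethyl-2-(3-methylbut-2-en-1-yl)oct-6-en-1-yl]propanedioate | COC(=O)C(C(=O)OC)C[C@@H](CC=C(C)C)C(C)(C)[C@H](CC=C(C)C)C#C
F5 | step 7 | 5-methoxy-3,3-dimethyl-5-oxopentanoic acid | COC(=O)CC(C)(C)CC(=O)O
F6 | step 7 | methyl 5-[(4S)-4-benzyl-2-oxo-1,3-oxazolidin-3-yl]-3,3-dimethyl-5-oxopentanoate | COC(=O)CC(C)(C)CC(=O)N1[C@@H](Cc2ccccc2)COC1=O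
F7 | step 7 | methyl (4S)-4-{[(4S)-4-benzyl-2-oxo-1,3-oxazolidin-3-yl]carbonyl}-3,3,7-trimethyloct-6-enoate | COC(=O)CC(C)(C)[C@H](CC=C(C)C)C(=O)N1[C@@H](Cc2ccccc2)COC1=O
F8 | step 7 | (5S)-4,4-dimethyl-5-(3-methylbut-2-en-1-yl)tetrahydro-2H-pyran-2-one | O=C1CC(C)(C)[C@H](CC=C(C)C)CO1
F9 | step 7 | (3S,5S)-4,4-dimethyl-3,5-bis(3-methylbut-2-en-1-yl)tetrahydro-2H-pyran-2-one (trans) | O=C1OC[C@@H](CC=C(C)C)C(C)(C)[C@@H]1CC=C(C)C
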